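## Retrosynthetic overview

- Ring A is opened at C8–C8a: the 8-hydroxy-5,6,7-trimethoxy arene comes from a 4π ring opening/6π electrocyclisation of a 4-methoxycyclobutenone on C5 of a 2-aryl-2,3-dihydro-4H-pyran-4-one. Dimethyl squarate supplies C5–C8 with all four oxygens.
- Ring C is opened at O1–C2 and C3–C4: a catalytic asymmetric formal hetero-Diels–Alder reaction of veratraldehyde (ring B, bought) with a Danishefsky-type diene sets C2.
- Both disconnections are run in one flask on a diene that already carries the cyclobutenone: ring C forms first (0 °C to rt), then ring A (110 °C).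
- The diene comes from dimethyl squarate and a dienyllithium. The silyl enol ether masks the ketone during lithiation and later serves as the diene.
- The dienyllithium comes from (E)-4-methoxybut-3-en-2-one by α-iodination and silylation.

Assumption: (S)-BINOL/Ti(OiPr)4 is taken to direct attack to the Si face of the aryl aldehyde, which gives (S) at C2; if the measured sense is opposite, (R)-BINOL is used with no other change.

Compounds 6, 7 and 9–12 are mixtures of epimers at centres that disappear when ring A aromatises; only C2 is controlled.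

## Route

Step 1
Reactants: 1 (E)-4-methoxybut-3-en-2-one
Product: 2 (Z)-3-iodo-4-methoxybut-3-en-2-one
Conditions: NIS (1.1 equiv), MeCN, 0 °C → rt, dark
Reagents that add atoms: N-iodosuccinimide, O=C1CCC(=O)N1I
Why: C3 of this push–pull enol ether is its nucleophilic carbon, so electrophilic α-iodination (iodonium transfer, then loss of the C3 proton from the oxocarbenium ion) gives the iodide, which settles as the Z isomer with OMe trans to acetyl and cis to iodine.

Step 2
Reactants: 2 (Z)-3-iodo-4-methoxybut-3-en-2-one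
Product: 3 {[(3Z)-3-iodo-4-methoxybuta-1,3-dien-2-yl]oxy}triisopropylsilane
Conditions: TIPSOTf (1.2 equiv), Et3N (1.5 equiv), Et2O, 0 °C
Reagents that add atoms: triisopropylsilyl trifluoromethanesulfonate, CC(C)[Si](C(C)C)(C(C)C)OS(=O)(=O)C(F)(F)F
Why: Soft enolisation and O-silylation of the methyl ketone (the standard Danishefsky-diene preparation) can only occur at the methyl group, and the bulky silyl group is chosen so that the later vinyllithium does not undergo a 1,3 O→C silyl shift (retro-Brook rearrangement).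

Step 3
Reactants: 3 {[(3Z)-3-iodo-4-methoxybuta-1,3-dien-2-yl]oxy}triisopropylsilane; 4 dimethyl squarate
Product: 7 2,3,4-trimethoxy-4-[(1E)-1-methoxy-3-(triisopropylsilyloxy)buta-1,3-dien-2-yl]cyclobut-2-en-1-one (racemic), via dienyllithium 5 (not isolated), via lithium alkoxide 6 (not isolated)
Conditions: t-BuLi (2.0 equiv), Et2O, −78 °C, 10 min; cannulate into 4 (1.1 equiv), THF, −78 °C; MeOTf (1.5 equiv), −78 → 0 °C; purify at or below rt on Et3N-deactivated silica
Reagents that add atoms: methyl trifluoromethanesulfonate, COS(=O)(=O)C(F)(F)F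
Why: Iodine–lithium exchange proceeds with retention to a vinyllithium chelated by the cis methoxy group (no anti β-elimination is possible), this adds 1,2 to one squarate carbonyl (Moore–Liebeskind squarate addition), and the tertiary lithium alkoxide is O-methylated in the flask (Williamson-type alkylation); the new quaternary centre is racemic and is erased in step 4.

Step 4
Reactants: 7 2,3,4-trimethoxy-4-[(1E)-1-methoxy-3-(triisopropylsilyloxy)buta-1,3-dien-2-yl]cyclobut-2-en-1-one; 8 3,4-dimethoxybenzaldehyde (veratraldehyde)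
Product: 13 (2S)-2-(3,4-dimethoxyphenyl)-8-hydroxy-5,6,7-trimethoxy-2,3-dihydro-4H-chromen-4-one, via cycloadduct 9 (not isolated), via pyranone 10 (not isolated), via dienylketene 11 (not isolated), via cyclohexadienone 12 (not isolated)
Conditions: Ti(OiPr)4 (10 mol%), (S)-BINOL (20 mol%), 4 Å MS, toluene, 0 °C → rt; then TFA (10 mol%), 0 °C, 30 min; then 2,6-lutidine (20 mol%), 110 °C, 2 h, Ar
Reagents that add atoms: none
Why: Proposed new method: a BINOL–titanium-catalysed Mukaiyama aldol/ring closure (a formal asymmetric hetero-Diels–Alder reaction of a Danishefsky-type diene, the closest known reaction) delivers the diene CH2 terminus to the Si face of the aldehyde and sets C2 as S, catalytic acid then expels methanol and the silyl group to give the 5-substituted dihydropyranone (ring C), and heating starts the Moore–Liebeskind cascade (conrotatory 4π opening with the methoxy group rotating outward, 6π electrocyclisation of the dienylketene onto C6 of the pyranone, tautomerisation) that builds ring A with the ketene oxygen as the free 8-OH and the squarate-derived methoxy groups at C5, C6 and C7; each stage is known on its own, the telescoped sequence on a cyclobutenone-bearing diene is not.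

## Compound list

1 | (E)-4-methoxybut-3-en-2-one | CO/C=C/C(C)=O | starting material
2 | (Z)-3-iodo-4-methoxybut-3-en-2-one | CO/C=C(\I)C(C)=O | intermediate
3 | {[(3Z)-3-iodo-4-methoxybuta-1,3-dien-2-yl]oxy}triisopropylsilane | CO/C=C(\I)C(=C)O[Si](C(C)C)(C(C)C)C(C)C | intermediate
4 | dimethyl squarate (3,4-dimethoxycyclobut-3-ene-1,2-dione) | COC1=C(OC)C(=O)C1=O | starting material
5 | [(1E)-1-methoxy-3-(triisopropylsilyloxy)buta-1,3-dien-2-yl]lithium (Li cis to OMe; formed in the flask) | [Li]/C(=C\OC)C(=C)O[Si](C(C)C)(C(C)C)C(C)C | intermediate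
6 | lithium 2,3-dimethoxy-1-[(1E)-1-methoxy-3-(triisopropylsilyloxy)buta-1,3-dien-2-yl]-4-oxocyclobut-2-en-1-olate (racemic; formed in the flask) | CO/C=C(/C(=C)O[Si](C(C)C)(C(C)C)C(C)C)C1(O[Li])C(OC)=C(OC)C1=O | intermediate
7 | 2,3,4-trimethoxy-4-[(1E)-1-methoxy-3-(triisopropylsilyloxy)buta-1,3-dien-2-yl]cyclobut-2-en-1-one (racemic) | CO/C=C(/C(=C)O[Si](C(C)C)(C(C)C)C(C)C)C1(OC)C(OC)=C(OC)C1=O | intermediate
8 | 3,4-dimethoxybenzaldehyde (veratraldehyde) | COc1ccc(C=O)cc1OC | starting material
9 | (2S)-2-(3,4-dimethoxyphenyl)-6-methoxy-5-(1,2,3-trimethoxy-4-oxocyclobut-2-en-1-yl)-4-(triisopropylsilyloxy)-3,6-dihydro-2H-pyran (epimers at C6 and at the cyclobutenone carbon; formed in the flask) | COc1ccc([C@@H]2CC(O[Si](C(C)C)(C(C)C)C(C)C)=C(C(OC)O2)C3(OC)C(OC)=C(OC)C3=O)cc1OC | intermediate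
10 | (2S)-2-(3,4-dimethoxyphenyl)-5-(1,2,3-trimethoxy-4-oxocyclobut-2-en-1-yl)-2,3-dihydro-4H-pyran-4-one (epimers at the cyclobutenone carbon; formed in the flask) | COc1ccc([C@@H]2CC(=O)C(=CO2)C3(OC)C(OC)=C(OC)C3=O)cc1OC | intermediate
11 | (2S)-2-(3,4-dimethoxyphenyl)-5-[(1Z)-1,2,3-trimethoxy-4-oxobuta-1,3-dien-1-yl]-2,3-dihydro-4H-pyran-4-one (dienylketene; formed in the flask) | COc1ccc([C@@H]2CC(=O)C(=CO2)/C(OC)=C(OC)\C(OC)=C=O)cc1OC | intermediate
12 | (2S)-2-(3,4-dimethoxyphenyl)-5,6,7-trimethoxy-2,3-dihydro-4H-chromene-4,8(8aH)-dione (epimers at C8a; formed in the flask) | COc1ccc([C@@H]2CC(=O)C3=C(OC)C(OC)=C(OC)C(=O)C3O2)cc1OC | intermediate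
13 | (2S)-2-(3,4-dimethoxyphenyl)-8-hydroxy-5,6,7-trimethoxy-2,3-dihydro-4H-chromen-4-one | COc1ccc([C@@H]2CC(=O)c3c(c(O)c(OC)c(OC)c3OC)O2)cc1OC | target

## Totals and risks

Total step count: 4. Longest linear sequence: 4 (1 → 2 → 3 → 7 → 13); 4 and 8 enter convergently.

Steps most likely to fail:

1. Step 4. The diene is hindered and carries Lewis-basic groups, the aldehyde is electron-rich, and the acid and heat stages must not touch the cyclobutenone ether or the benzylic C2–O bond. Fallback, setting out from 3 and 8 and coming back at 10: the rings are made separately. The same BINOL/Ti(OiPr)4 reaction is run on the small diene 3 to give (2S)-2-(3,4-dimethoxyphenyl)-5-iodo-6-methoxy-4-(triisopropylsilyloxy)-3,6-dihydro-2H-pyran F1, and TFA converts this into (2S)-2-(3,4-dimethoxyphenyl)-5-iodo-2,3-dihydro-4H-pyran-4-one F2. Iodine–magnesium exchange (iPrMgCl·LiCl, THF, −40 °C; the vinylogous-ester carbonyl is tolerated) gives chloro[(2S)-2-(3,4-dimethoxyphenyl)-4-oxo-3,4-dihydro-2H-pyran-5-yl]magnesium F3. This adds to 4 to give the chloromagnesium alkoxide of the squarate adduct F4, and NH4Cl work-up gives (2S)-2-(3,4-dimethoxyphenyl)-5-(1-hydroxy-2,3-dimethoxy-4-oxocyclobut-2-en-1-yl)-2,3-dihydro-4H-pyran-4-one F5. MeI/Ag2O in MeCN methylates the tertiary alcohol to 10, which is heated in toluene at 110 °C to 13.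

2. Step 3. The vinyllithium may decompose, or the in-flask methylation may be incomplete. Fallback, setting out from 3 and coming back at 7: a less basic organomagnesium is used and C–C bond formation is separated from etherification. iPrMgCl·LiCl (THF, −20 °C) gives chloro[(1Z)-1-methoxy-3-(triisopropylsilyloxy)buta-1,3-dien-2-yl]magnesium F6. Addition to 4 gives the chloromagnesium alkoxide F7, and NH4Cl work-up gives the isolated alcohol 4-hydroxy-2,3-dimethoxy-4-[(1E)-1-methoxy-3-(triisopropylsilyloxy)buta-1,3-dien-2-yl]cyclobut-2-en-1-one F8. MeI/Ag2O then gives 7.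

3. Step 1. Iodination may be slow, may occur at the methyl group, or may give the wrong alkene geometry. Fallback, setting out from 1 and coming back at 5: addition–elimination replaces direct substitution. Br2 (CH2Cl2, −78 °C) gives 3,4-dibromo-4-methoxybutan-2-one F9, and Et3N eliminates HBr to give (Z)-3-bromo-4-methoxybut-3-en-2-one F10. TIPSOTf/Et3N gives {[(3Z)-3-bromo-4-methoxybuta-1,3-dien-2-yl]oxy}triisopropylsilane F11, and bromine–lithium exchange (t-BuLi, 2 equiv, −78 °C) gives 5.

## Further compounds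

F1 | step 4 | (2S)-2-(3,4-dimethoxyphenyl)-5-iodo-6-methoxy-4-(triisopropylsilyloxy)-3,6-dihydro-2H-pyran | COc1ccc([C@@H]2CC(O[Si](C(C)C)(C(C)C)C(C)C)=C(I)C(OC)O2)cc1OC
F2 | step 4 | (2S)-2-(3,4-dimethoxyphenyl)-5-iodo-2,3-dihydro-4H-pyran-4-one | COc1ccc([C@@H]2CC(=O)C(I)=CO2)cc1OC
F3 | step 4 | chloro[(2S)-2-(3,4-dimethoxyphenyl)-4-oxo-3,4-dihydro-2H-pyran-5-yl]magnesium | COc1ccc([C@@H]2CC(=O)C([Mg]Cl)=CO2)cc1OC
F4 | step 4 | chloromagnesium 1-[(2S)-2-(3,4-dimethoxyphenyl)-4-oxo-3,4-dihydro-2H-pyran-5-yl]-2,3-dimethoxy-4-oxocyclobut-2-en-1-olate | COc1ccc([C@@H]2CC(=O)C(=CO2)C3(O[Mg]Cl)C(OC)=C(OC)C3=O)cc1OC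
F5 | step 4 | (2S)-2-(3,4-dimethoxyphenyl)-5-(1-hydroxy-2,3-dimethoxy-4-oxocyclobut-2-en-1-yl)-2,3-dihydro-4H-pyran-4-one | COc1ccc([C@@H]2CC(=O)C(=CO2)C3(O)C(OC)=C(OC)C3=O)cc1OC
F6 | step 3 | chloro[(1Z)-1-methoxy-3-(triisopropylsilyloxy)buta-1,3-dien-2-yl]magnesium | Cl[Mg]/C(=C\OC)C(=C)O[Si](C(C)C)(C(C)C)C(C)C
F7 | step 3 | chloromagnesium 2,3-dimethoxy-1-[(1E)-1-methoxy-3-(triisopropylsilyloxy)buta-1,3-dien-2-yl]-4-oxocyclobut-2-en-1-olate | CO/C=C(/C(=C)O[Si](C(C)C)(C(C)C)C(C)C)C1(O[Mg]Cl)C(OC)=C(OC)C1=O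
F8 | step 3 | 4-hydroxy-2,3-dimethoxy-4-[(1E)-1-methoxy-3-(triisopropylsilyloxy)buta-1,3-dien-2-yl]cyclobut-2-en-1-one | CO/C=C(/C(=C)O[Si](C(C)C)(C(C)C)C(C)C)C1(O)C(OC)=C(OC)C1=O
F9 | step 1 | 3,4-dibromo-4-methoxybutan-2-one | COC(Br)C(Br)C(C)=O
F10 | step 1 | (Z)-3-bromo-4-methoxybut-3-en-2-one | CO/C=C(\Br)C(C)=O
F11 | step 1 | {[(3Z)-3-bromo-4-methoxybuta-1,3-dien-2-yl]oxy}triisopropylsilane | CO/C=C(\Br)C(=C)O[Si](C(C)C)(C(C)C)C(C)C
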